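**Plan**
1. Retrosynthesis first removes the two acyl groups and C12 (CO and MeOH on a C7 ethynyl group). The 3-oxy-Δ4 unit is then traced to a 3-silyloxy-Δ3 enol ether (Saegusa retron), and the C14 methyl to a lactone carbonyl bonded to the C8 oxygen.
2. The key cut breaks C1–C2 and C5–C10 together: a type 1 intramolecular Diels–Alder reaction of the diene C2=C3(OSi)–C4(Me)=C5 with the exocyclic C10=C1 alkene of an α-methylene-γ-butyrolactone, tethered through C6–C7–C8–C9. Rings A and B arise in this one step.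
3. Enabling feature: on ring B the C10 methyl (C14) and the C8 oxygen are cis-1,3-diaxial, so one carbonyl carbon can bridge them. This lactone activates the dienophile and forces the C10 configuration. The C3 oxygen para to C10, with C4=C5 between them, is the mark of a 2-oxydiene adduct.
4. Forward: a C5–C9 allylic alcohol is epoxidised (Sharpless), opened at C7 by a silylalkynylalane, extended at C9 by acetylide and cyclocarbonylated to the lactone. Wittig enone, silyl dienol ether and cycloaddition follow, then Saegusa, Luche, lactone-to-methyl, two acylations and alkyne methoxycarbonylation.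
5. Stereochemistry: C8 and C7 come from the Sharpless epoxidation and its invertive opening; C10 is relayed from C8 through the lactone bridge; C3 comes from axial hydride delivery anti to C14; C5 is transient.

Key step: step 10

Remark on numbering: eudesmane numbering is used from the chain stage on (ring A = C1–C5 and C10, ring B = C5–C10, C14 on C10, C15 on C4, C11 on C7, C13 the terminal carbon of the C7 side chain, C12 the ester carbon).
Assumption: ylide 13, acid 23 and D-(−)-diisopropyl tartrate are taken as commercial, and the bulky silyl group on the C7 alkyne is assumed to keep that alkyne inert in steps 6 and 11.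

**Step 1**
Reactants: 1 3-[(tert-butyldimethylsilyl)oxy]propanal; 2 triethyl phosphonoacetate
Product: 3 ethyl (2E)-5-[(tert-butyldimethylsilyl)oxy]pent-2-enoate
Conditions: NaH, THF, 0 °C → rt
Reagents that add atoms: none
Why: Horner–Wadsworth–Emmons olefination of an unbranched aldehyde with the stabilised phosphonate anion should give the (E)-enoate (C7=C8).

**Step 2**
Reactants: 3 ethyl (2E)-5-[(tert-butyldimethylsilyl)oxy]pent-2-enoate
Product: 4 (2E)-5-[(tert-butyldimethylsilyl)oxy]pent-2-en-1-ol
Conditions: i-Bu2AlH (2.2 equiv), CH2Cl2, −78 °C; aq. potassium sodium tartrate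
Reagents that add atoms: none
Why: 1,2-reduction of an α,β-unsaturated ester to the allylic alcohol with i-Bu2AlH leaves the alkene geometry and the silyl ether untouched.

**Step 3**
Reactants: 4 (2E)-5-[(tert-butyldimethylsilyl)oxy]pent-2-en-1-ol
Product: 5 [(2R,3R)-3-{2-[(tert-butyldimethylsilyl)oxy]ethyl}oxiran-2-yl]methanol
Conditions: Ti(OiPr)4 (10 mol %), D-(−)-diisopropyl tartrate (12 mol %), t-BuOOH, 4 Å molecular sieves, CH2Cl2, −20 °C
Reagents that add atoms: tert-butyl hydroperoxide, CC(C)(C)OO
Why: Sharpless asymmetric epoxidation of an (E)-allylic alcohol; the D-(−)-tartrate ligand directs oxygen to the face that gives the (2R,3R)-epoxide, which fixes C8 and, after inversion in step 4, C7.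

**Step 4**
Reactants: 5 [(2R,3R)-3-{2-[(tert-butyldimethylsilyl)oxy]ethyl}oxiran-2-yl]methanol; 6 ethynyltriisopropylsilane
Product: 7 (2S,3R)-3-{2-[(tert-butyldimethylsilyl)oxy]ethyl}-5-(triisopropylsilyl)pent-4-yne-1,2-diol
Conditions: 6, n-BuLi, toluene, 0 °C; Et2AlCl; then 5, 0 °C → rt; aq. potassium sodium tartrate
Reagents that add atoms: none
Why: regioselective C3 opening of a 2,3-epoxy alcohol by a diethylalkynylalane (the aluminium alkoxide activates the epoxide and the alkynyl group attacks the distal carbon with inversion) sets C7 and gives the C7/C8 relationship that becomes cis on ring B.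

**Step 5**
Reactants: 7 (2S,3R)-3-{2-[(tert-butyldimethylsilyl)oxy]ethyl}-5-(triisopropylsilyl)pent-4-yne-1,2-diol
Product: 10 (4R,5R)-5-{2-[(tert-butyldimethylsilyl)oxy]ethyl}-7-(triisopropylsilyl)hepta-1,6-diyn-4-ol, via primary tosylate 8 (not isolated), via terminal epoxide 9 (not isolated)
Conditions: NaH (2.2 equiv), N-tosylimidazole, THF, 0 °C → rt; then LiC≡CH·H2NCH2CH2NH2, DMSO, rt; H2O
Reagents that add atoms: lithium acetylide (ethylenediamine complex), [Li+].[C-]#C
Why: one-flask diol-to-epoxide conversion (selective primary sulfonylation, then internal Williamson displacement with retention at C8) followed by SN2 opening of the terminal epoxide by acetylide installs the C9–C10≡C1 unit.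

**Step 6**
Reactants: 10 (4R,5R)-5-{2-[(tert-butyldimethylsilyl)oxy]ethyl}-7-(triisopropylsilyl)hepta-1,6-diyn-4-ol
Product: 11 (5R)-5-[(3R)-1-[(tert-butyldimethylsilyl)oxy]-5-(triisopropylsilyl)pent-4-yn-3-yl]-3-methylidenedihydrofuran-2(3H)-one
Conditions: PdCl2 (5 mol %), SnCl2 (5 mol %), PPh3 (10 mol %), CO (7 bar), MeCN, 75 °C
Reagents that add atoms: carbon monoxide, [C-]#[O+]
Why: palladium-catalysed cyclocarbonylation of a homopropargylic alcohol (alkoxycarbonyl–palladium formation, syn insertion of the terminal alkyne, protonolysis) should give the α-methylene-γ-butyrolactone with C14 from CO, while the hindered silylated internal alkyne should not insert.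

**Step 7**
Reactants: 11 (5R)-5-[(3R)-1-[(tert-butyldimethylsilyl)oxy]-5-(triisopropylsilyl)pent-4-yn-3-yl]-3-methylidenedihydrofuran-2(3H)-one
Product: 12 (5R)-5-[(3R)-1-hydroxy-5-(triisopropylsilyl)pent-4-yn-3-yl]-3-methylidenedihydrofuran-2(3H)-one
Conditions: HF·pyridine, pyridine, THF, 0 °C → rt
Reagents that add atoms: none
Why: buffered fluoride cleavage of a primary silyl ether should spare the alkynylsilane and the base-sensitive methylene lactone.

**Step 8**
Reactants: 12 (5R)-5-[(3R)-1-hydroxy-5-(triisopropylsilyl)pent-4-yn-3-yl]-3-methylidenedihydrofuran-2(3H)-one; 13 3-(triphenylphosphoranylidene)butan-2-one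
Product: 15 (5R)-3-methylidene-5-[(3R,5E)-6-methyl-7-oxo-1-(triisopropylsilyl)oct-5-en-1-yn-3-yl]dihydrofuran-2(3H)-one, via aldehyde 14 (not isolated)
Conditions: Dess–Martin periodinane, pyridine, CH2Cl2, 0 °C → rt; then 13, toluene, 80 °C
Reagents that add atoms: none
Why: Dess–Martin oxidation followed in the same flask by Wittig olefination with a stabilised α-branched keto ylide should give the (E)-trisubstituted enone (C4=C5).

**Step 9**
Reactants: 15 (5R)-3-methylidene-5-[(3R,5E)-6-methyl-7-oxo-1-(triisopropylsilyl)oct-5-en-1-yn-3-yl]dihydrofuran-2(3H)-one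
Product: 16 (5R)-5-[(3R,5E)-7-[(tert-butyldimethylsilyl)oxy]-6-methyl-1-(triisopropylsilyl)octa-5,7-dien-1-yn-3-yl]-3-methylidenedihydrofuran-2(3H)-one
Conditions: t-BuMe2SiOTf (1.2 equiv), Et3N, CH2Cl2, −78 → 0 °C
Reagents that add atoms: tert-butyldimethylsilyl trifluoromethanesulfonate, CC(C)(C)[Si](C)(C)OS(=O)(=O)C(F)(F)F
Why: soft enolisation of the methyl ketone at its α′-methyl group (silyl triflate and amine) gives the cross-conjugated 2-silyloxydiene; the lactone is enolised far more slowly.

**Step 10**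
Reactants: 16 (5R)-5-[(3R,5E)-7-[(tert-butyldimethylsilyl)oxy]-6-methyl-1-(triisopropylsilyl)octa-5,7-dien-1-yn-3-yl]-3-methylidenedihydrofuran-2(3H)-one
Product: 17 tricyclic lactone: trans-fused octalin with 3-[(tert-butyldimethylsilyl)oxy]-Δ3 enol ether, 4-methyl, 5α-H, 7β-[(triisopropylsilyl)ethynyl] and the C14 carbonyl on C10 lactonised to the 8β-oxygen
Conditions: toluene (0.005 M), 2,6-di-tert-butyl-4-methylphenol (cat.), 130 °C, sealed tube
Reagents that add atoms: none
Why: Thermal, concerted but asynchronous normal-electron-demand [4+2] cycloaddition between the 2-silyloxydiene C2=C3(OSi)–C4(Me)=C5 and the exocyclic C10=C1 alkene of the α-methylene-γ-butyrolactone, joined by the C6–C7–C8–C9 tether; the closest known reaction types are thermal type 1 intramolecular Diels–Alder reactions of 1,3,9-decatrienes to eudesmane octalins and Diels–Alder additions of silyloxydienes to α-methylene lactones. Ring A closes as the new cyclohexene of the cycloaddition itself (bonds C1–C2 and C5–C10), and ring B closes as a six-membered chair-like ring through the four-atom tether when C5 bonds to C10, which at the same time completes a 6-oxabicyclo[3.2.1]octan-7-one. C10 is controlled by the lactone: the diene is tied to C8 and can reach only the alkene face syn to C7, and because C14 and the C8 oxygen are already bonded, the new quaternary centre must carry C14 cis to that oxygen. C5 depends on the endo or exo mode; the endo arrangement of the diene over the lactone carbonyl (trans fusion, 5α-H) is expected, and since this centre is removed in step 11 either mode converges. The regiochemistry imposed by the tether (C2 to C1, C5 to C10) matches the electronic preference (donor-flanked diene terminus C2 to the β-carbon of the acrylate unit) and the C7 alkynyl group sits equatorial in the chair-like tether, so the only selectivity needed is intramolecular over intermolecular reaction, which high dilution and a radical inhibitor should secure.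

**Step 11**
Reactants: 17 tricyclic silyl enol ether lactone
Product: 18 enone lactone: 3-oxo-Δ4(5), 4-methyl, 7β-[(triisopropylsilyl)ethynyl], C14(=O)–O–C8β bridge
Conditions: Pd(OAc)2 (1.2 equiv), MeCN, 40 °C
Reagents that add atoms: none
Why: Saegusa–Ito oxidation: transmetalation of the silyl enol ether to a palladium enolate at C4 and β-hydride elimination of H5 should give the conjugated tetrasubstituted enone and remove the transient C5 centre.

**Step 12**
Reactants: 18 enone lactone
Product: 19 allylic alcohol lactone: 3β-hydroxy-Δ4, otherwise as 18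
Conditions: NaBH4, CeCl3·7H2O, MeOH, −40 → 0 °C
Reagents that add atoms: none
Why: Luche 1,2-reduction; axial hydride delivery on the α face, anti to the axial C10–C14 bond, should give the equatorial 3β-alcohol (3S) and leave the lactone intact.

**Step 13**
Reactants: 19 allylic alcohol lactone
Product: 20 lactol: C14 hemiacetal (both anomers) bridged to O8, 3β-hydroxy-Δ4, 7β-[(triisopropylsilyl)ethynyl]
Conditions: i-Bu2AlH (2.5 equiv), CH2Cl2, −78 °C; aq. potassium sodium tartrate
Reagents that add atoms: none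
Why: partial reduction of a lactone to the lactol with i-Bu2AlH at low temperature, where the tetrahedral aluminium hemiacetal persists until work-up.

**Step 14**
Reactants: 20 lactol
Product: 22 diol: 4,10β-dimethyl-7β-[(triisopropylsilyl)ethynyl]-Δ4-octalin-3β,8β-diol, via tosylhydrazone 21 (not isolated)
Conditions: TsNHNH2, THF, 50 °C; then catecholborane, CHCl3, 0 °C; NaOAc·3H2O, 60 °C
Reagents that add atoms: none
Why: the lactol reacts through its hydroxy aldehyde form with tosylhydrazide, and Kabalka-type reduction of the tosylhydrazone (hydride transfer to C=N, then acetate-induced loss of sulfinate and dinitrogen, a mild Wolff–Kishner-type deoxygenation) should turn C14 into the methyl group and release the 8β-hydroxyl.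

**Step 15**
Reactants: 22 diol; 23 (2E)-3-methylpent-2-enoic acid
Product: 24 3β-{[(2E)-3-methylpent-2-enoyl]oxy}-4,10β-dimethyl-7β-[(triisopropylsilyl)ethynyl]-Δ4-octalin-8β-ol
Conditions: 23 (1.1 equiv), N,N′-dicyclohexylcarbodiimide, 4-(dimethylamino)pyridine (cat.), CH2Cl2, 0 °C
Reagents that add atoms: none
Why: Steglich esterification; the equatorial allylic 3β-hydroxyl should be acylated in preference to the axial 8β-hydroxyl, which is syn-diaxial to the C10 methyl and flanked by the C7 branch.

**Step 16**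
Reactants: 24 hydroxy ester
Product: 25 8β-acetoxy-3β-{[(2E)-3-methylpent-2-enoyl]oxy}-4,10β-dimethyl-7β-[(triisopropylsilyl)ethynyl]-Δ4-octalin
Conditions: Ac2O, 4-(dimethylamino)pyridine (cat.), pyridine, 40 °C
Reagents that add atoms: acetic anhydride, CC(=O)OC(C)=O
Why: nucleophile-catalysed acetylation of the remaining hindered secondary alcohol.

**Step 17**
Reactants: 25 silylalkyne diester
Product: 26 8β-acetoxy-7β-ethynyl-3β-{[(2E)-3-methylpent-2-enoyl]oxy}-4,10β-dimethyl-Δ4-octalin
Conditions: Bu4NF, AcOH, THF, 0 °C → rt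
Reagents that add atoms: none
Why: fluoride-induced protodesilylation of the alkynylsilane, buffered with acetic acid so that both esters should survive.

**Step 18**
Reactants: 26 terminal alkyne
Product: 27 methyl 2-[(2R,3R,4aR,7S)-3-acetoxy-4a,8-dimethyl-7-{[(2E)-3-methylpent-2-enoyl]oxy}-1,2,3,4,4a,5,6,7-octahydronaphthalen-2-yl]prop-2-enoate (target)
Conditions: Pd(OAc)2 (2 mol %), 2-(diphenylphosphino)pyridine (8 mol %), CH3SO3H (8 mol %), CO (20 bar), MeOH, 50 °C
Reagents that add atoms: carbon monoxide, [C-]#[O+]; methanol, CO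
Why: palladium-catalysed Markovnikov hydromethoxycarbonylation of a terminal alkyne (pyridylphosphine and sulfonic acid catalyst system) should place CO2Me on the internal carbon C11 to give the 2-substituted acrylate; no free hydroxyl is left to lactonise.

**Compound list**
1 | 3-[(tert-butyldimethylsilyl)oxy]propanal | O=CCCO[Si](C)(C)C(C)(C)C | starting material
2 | triethyl phosphonoacetate | CCOC(=O)CP(=O)(OCC)OCC | starting material
3 | ethyl (2E)-5-[(tert-butyldimethylsilyl)oxy]pent-2-enoate | CCOC(=O)/C=C/CCO[Si](C)(C)C(C)(C)C | intermediate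
4 | (2E)-5-[(tert-butyldimethylsilyl)oxy]pent-2-en-1-ol | OC/C=C/CCO[Si](C)(C)C(C)(C)C | intermediate
5 | [(2R,3R)-3-{2-[(tert-butyldimethylsilyl)oxy]ethyl}oxiran-2-yl]methanol | OC[C@H]1O[C@@H]1CCO[Si](C)(C)C(C)(C)C | intermediate
6 | ethynyltriisopropylsilane | C#C[Si](C(C)C)(C(C)C)C(C)C | starting material
7 | (2S,3R)-3-{2-[(tert-butyldimethylsilyl)oxy]ethyl}-5-(triisopropylsilyl)pent-4-yne-1,2-diol | OC[C@@H](O)[C@@H](C#C[Si](C(C)C)(C(C)C)C(C)C)CCO[Si](C)(C)C(C)(C)C | intermediate
8 | primary mono-p-toluenesulfonate of diol 7 (not isolated) | Cc1ccc(cc1)S(=O)(=O)OC[C@@H](O)[C@@H](C#C[Si](C(C)C)(C(C)C)C(C)C)CCO[Si](C)(C)C(C)(C)C | intermediate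
9 | tert-butyldimethyl{[(3R)-3-[(2S)-oxiran-2-yl]-5-(triisopropylsilyl)pent-4-yn-1-yl]oxy}silane (not isolated) | C1O[C@H]1[C@@H](C#C[Si](C(C)C)(C(C)C)C(C)C)CCO[Si](C)(C)C(C)(C)C | intermediate
10 | (4R,5R)-5-{2-[(tert-butyldimethylsilyl)oxy]ethyl}-7-(triisopropylsilyl)hepta-1,6-diyn-4-ol | C#CC[C@@H](O)[C@@H](C#C[Si](C(C)C)(C(C)C)C(C)C)CCO[Si](C)(C)C(C)(C)C | intermediate
11 | (5R)-5-[(3R)-1-[(tert-butyldimethylsilyl)oxy]-5-(triisopropylsilyl)pent-4-yn-3-yl]-3-methylidenedihydrofuran-2(3H)-one | CC(C)(C)[Si](C)(C)OCC[C@H](C#C[Si](C(C)C)(C(C)C)C(C)C)[C@H]1CC(=C)C(=O)O1 | intermediate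
12 | (5R)-5-[(3R)-1-hydroxy-5-(triisopropylsilyl)pent-4-yn-3-yl]-3-methylidenedihydrofuran-2(3H)-one | OCC[C@H](C#C[Si](C(C)C)(C(C)C)C(C)C)[C@H]1CC(=C)C(=O)O1 | intermediate
13 | 3-(triphenylphosphoranylidene)butan-2-one | CC(=O)C(C)=P(c1ccccc1)(c1ccccc1)c1ccccc1 | starting material
14 | (3R)-3-[(2R)-4-methylidene-5-oxooxolan-2-yl]-5-(triisopropylsilyl)pent-4-ynal (not isolated) | O=CC[C@H](C#C[Si](C(C)C)(C(C)C)C(C)C)[C@H]1CC(=C)C(=O)O1 | intermediate
15 | (5R)-3-methylidene-5-[(3R,5E)-6-methyl-7-oxo-1-(triisopropylsilyl)oct-5-en-1-yn-3-yl]dihydrofuran-2(3H)-one | CC(=O)/C(C)=C/C[C@H](C#C[Si](C(C)C)(C(C)C)C(C)C)[C@H]1CC(=C)C(=O)O1 | intermediate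
16 | (5R)-5-[(3R,5E)-7-[(tert-butyldimethylsilyl)oxy]-6-methyl-1-(triisopropylsilyl)octa-5,7-dien-1-yn-3-yl]-3-methylidenedihydrofuran-2(3H)-one | C=C(O[Si](C)(C)C(C)(C)C)/C(C)=C/C[C@H](C#C[Si](C(C)C)(C(C)C)C(C)C)[C@H]1CC(=C)C(=O)O1 | intermediate
17 | tricyclic lactone: trans-fused octalin, 3-[(tert-butyldimethylsilyl)oxy]-Δ3, 4-methyl, 5α-H, 7β-[(triisopropylsilyl)ethynyl], C14(=O) on C10 lactonised to O8β | CC(C)[Si](C#C[C@H]1C[C@H]2C(C)=C(O[Si](C)(C)C(C)(C)C)CC[C@]23C[C@H]1OC3=O)(C(C)C)C(C)C | intermediate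
18 | enone lactone: 3-oxo-Δ4, 4-methyl, 7β-[(triisopropylsilyl)ethynyl], C14(=O)–O–C8β bridge | CC(C)[Si](C#C[C@H]1CC2=C(C)C(=O)CC[C@]23C[C@H]1OC3=O)(C(C)C)C(C)C | intermediate
19 | 3β-hydroxy-Δ4 lactone (3S), otherwise as 18 | CC(C)[Si](C#C[C@H]1CC2=C(C)[C@@H](O)CC[C@]23C[C@H]1OC3=O)(C(C)C)C(C)C | intermediate
20 | 3β-hydroxy-Δ4 lactol (C14 hemiacetal bridged to O8β, both anomers) | CC(C)[Si](C#C[C@H]1CC2=C(C)[C@@H](O)CC[C@]23C[C@H]1OC3O)(C(C)C)C(C)C | intermediate
21 | C14 (E)-tosylhydrazone of the 3β,8β-diol (not isolated) | CC(C)[Si](C#C[C@H]1CC2=C(C)[C@@H](O)CC[C@]2(/C=N/NS(=O)(=O)c3ccc(C)cc3)C[C@H]1O)(C(C)C)C(C)C | intermediate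
22 | 4,10β-dimethyl-7β-[(triisopropylsilyl)ethynyl]-Δ4-octalin-3β,8β-diol | CC(C)[Si](C#C[C@H]1CC2=C(C)[C@@H](O)CC[C@]2(C)C[C@H]1O)(C(C)C)C(C)C | intermediate
23 | (2E)-3-methylpent-2-enoic acid | CC/C(C)=C/C(=O)O | starting material
24 | 3β-{[(2E)-3-methylpent-2-enoyl]oxy}-4,10β-dimethyl-7β-[(triisopropylsilyl)ethynyl]-Δ4-octalin-8β-ol | CC(C)[Si](C#C[C@H]1CC2=C(C)[C@@H](OC(=O)/C=C(\C)CC)CC[C@]2(C)C[C@H]1O)(C(C)C)C(C)C | intermediate
25 | 8β-acetate of 24 | CC(C)[Si](C#C[C@H]1CC2=C(C)[C@@H](OC(=O)/C=C(\C)CC)CC[C@]2(C)C[C@H]1OC(C)=O)(C(C)C)C(C)C | intermediate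
26 | 8β-acetoxy-7β-ethynyl-3β-{[(2E)-3-methylpent-2-enoyl]oxy}-4,10β-dimethyl-Δ4-octalin | C#C[C@H]1CC2=C(C)[C@@H](OC(=O)/C=C(\C)CC)CC[C@]2(C)C[C@H]1OC(C)=O | intermediate
27 | methyl 2-[(2R,3R,4aR,7S)-3-acetoxy-4a,8-dimethyl-7-{[(2E)-3-methylpent-2-enoyl]oxy}-1,2,3,4,4a,5,6,7-octahydronaphthalen-2-yl]prop-2-enoate | C=C(C(=O)OC)[C@H]1CC2=C(C)[C@@H](OC(=O)/C=C(\C)CC)CC[C@]2(C)C[C@H]1OC(C)=O | target

**Step count and risks**
Total step count: 18. Longest linear sequence: 18 steps (1 → 27).

Steps most likely to fail: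

1. Step 10. The cycloaddition may be slow because the transition state is bridged, so thermal loss of the silyl enol ether or oligomerisation of the methylene lactone could compete. Fallback, setting out from enone 15 and coming back at 17: the diene would be generated catalytically as the cross-conjugated 2-aminodiene (pyrrolidine with AcOH, CHCl3, 40 °C), an amine-catalysed intramolecular [4+2] reaction that after hydrolytic work-up should give the saturated tricyclic 3-keto lactone F1 (4α-methyl, 5α-H). Silylation of F1 under equilibrating conditions (t-BuMe2SiCl, NaI, Et3N, MeCN, 50 °C) should give the more substituted enol ether, which is 17.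

2. Step 14. The bridged lactol may open incompletely towards the hydrazone, or the allylic C3 alcohol may ionise under the Lewis-acidic borane. Fallback, setting out from 17 and coming back at 22: LiAlH4 (THF, 0 °C) would reduce the lactone to the C14,8β-diol F2 with the silyl enol ether retained. Selective acylation of the primary C14 hydroxyl with PhOC(S)Cl and pyridine would give the O-phenyl thionocarbonate F3. Barton–McCombie deoxygenation (Bu3SnH, azobisisobutyronitrile, toluene, 110 °C) would give the C14-methyl silyl enol ether F4. Saegusa–Ito oxidation (Pd(OAc)2, MeCN) would give the 8β-hydroxy enone F5, and Luche reduction (NaBH4, CeCl3·7H2O, MeOH) would give 22.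

3. Step 18. The acid co-catalyst in methanol may cause solvolysis of the allylic C3 ester, or Markovnikov regiocontrol may be eroded at the branched propargylic position. Fallback, setting out from 26 and coming back at 27: bromoboration with B-bromo-9-borabicyclo[3.3.1]nonane (CH2Cl2, 0 °C) and protonolysis with AcOH would give the 2-bromoalkene F6. Base-buffered carbonylation (PdCl2(PPh3)2, CO, MeOH, Et3N, 60 °C) would then give 27.

**Further compounds**
F1 | step 10 | saturated tricyclic keto lactone: 3-oxo, 4α-methyl, 5α-H, 7β-[(triisopropylsilyl)ethynyl], C14(=O)–O–C8β bridge | CC(C)[Si](C#C[C@H]1C[C@H]2[C@H](C)C(=O)CC[C@]23C[C@H]1OC3=O)(C(C)C)C(C)C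
F2 | step 14 | diol from 17: C14 hydroxymethyl on C10, 8β-hydroxyl, silyl enol ether retained | CC(C)[Si](C#C[C@H]1C[C@H]2C(C)=C(O[Si](C)(C)C(C)(C)C)CC[C@]2(CO)C[C@H]1O)(C(C)C)C(C)C
F3 | step 14 | O-phenyl thionocarbonate of the primary C14 hydroxyl of F2 | CC(C)[Si](C#C[C@H]1C[C@H]2C(C)=C(O[Si](C)(C)C(C)(C)C)CC[C@]2(COC(=S)Oc3ccccc3)C[C@H]1O)(C(C)C)C(C)C
F4 | step 14 | 10β-methyl silyl enol ether with free 8β-hydroxyl | CC(C)[Si](C#C[C@H]1C[C@H]2C(C)=C(O[Si](C)(C)C(C)(C)C)CC[C@]2(C)C[C@H]1O)(C(C)C)C(C)C
F5 | step 14 | 8β-hydroxy-4,10β-dimethyl-7β-[(triisopropylsilyl)ethynyl]-Δ4-octalin-3-one | CC(C)[Si](C#C[C@H]1CC2=C(C)C(=O)CC[C@]2(C)C[C@H]1O)(C(C)C)C(C)C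
F6 | step 18 | 8β-acetoxy-7β-(1-bromoethenyl)-3β-{[(2E)-3-methylpent-2-enoyl]oxy}-4,10β-dimethyl-Δ4-octalin | C=C(Br)[C@H]1CC2=C(C)[C@@H](OC(=O)/C=C(\C)CC)CC[C@]2(C)C[C@H]1OC(C)=O
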